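## Analysis of the target

CNP0175424.1 is a glaucolide-type germacranolide: a ten-membered carbocycle (C1–C10) fused across C6–C7 to an α,β-unsaturated γ-lactone (O–C12(=O)–C11=C7), whose α-carbon C11 carries the C13 acetoxymethyl group. The ring bears a ketone at C1, a methyl group and a tertiary acetate at C10, a tiglate at C8 and a trans-4,5-epoxide with a methyl group on C4. There are five stereocentres, (4R,5R,6S,8S,10R). C4, C5 and C6 are contiguous, with the epoxide oxygen at C5 and the lactone oxygen at C6 threo (syn) to each other. The oxygens at C6, C8 and C10 are all syn along the C5–C1 chain, but C6 and C8 are separated by the sp2 carbon C7 and C10 is quaternary. The sensitive groups are the tertiary epoxide (acid), the butenolide with its acidic γ-hydrogen at C6 (base), the allylic esters at C8 and C13 (ionization by palladium, SN2′ attack) and the tertiary α-acyloxy ketone; a ten-membered 1,6-dicarbonyl compound is also prone to transannular aldol closure. The difficulty is to make a medium ring in which seven of ten carbons are functionalized without a low-yielding cyclization, and to relay configuration across a flexible ring. The strategy rests on one feature: C1 and C6 are both oxygenated and lie opposite each other in the ring. Joining them gives the carbon skeleton of a naphthalene with C1 and C6 as fusion carbons, methyl groups on C4 and C10 and oxygen on C8, so the ten-membered ring is the perimeter of an easily made bicycle.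

## Retrosynthetic reasoning

Acyl groups. The C8–O tigloyl bond and the C13–O acetyl bond of 28 are cut last, leading through 26 to diol 25 and acid chloride 27. These allylic esters would not survive palladium or enolate chemistry. The tertiary C10 acetate is placed much earlier, at 16, where nothing else can be acylated.

C11–C13 bond. 25 is cut between C11 and C13 to enol triflate 23 and the one-carbon stannane 24 (Stille coupling). The coupling is done on the C8 alcohol: a free C13 hydroxyl cis to a C8 ketone would be a γ-hydroxy enone that can cyclize to a furan. The C8 carbinol of 23 comes from ketone 22 by a reagent-controlled reduction, and 22 from enol 21 by sulfonylation.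

C7–C11 bond and lactone ring. The butenolide of 21 is opened at C7–C11. C7 is α to the C8 carbonyl that the naphthalene oxygen supplies, so it can act as the nucleophile. The two lactone carbons C11 and C12 come from 19, attached first to the C6 oxygen (20 from 18). The forward step is a Dieckmann-type closure that leaves an enol at C11 as the handle for C13.

Epoxide. In 18 the C4–O and C5–O bonds are cut back to the (E)-alkene of allylic alcohol 17. A hydroxyl-directed peracid epoxidation gives the threo relation between C5–O and C6–O, and syn addition to an E-alkene gives the trans-epoxide, so C4 and C5 follow from C6. Epoxidation of the enone with a nucleophilic peroxide followed by carbonyl reduction was considered for this stage; it was not chosen because reduction of an epoxy ketone normally gives the erythro isomer. The epoxide is made only after the acidic unmasking 16 → 17, so it never meets acid.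

C10–O bond. 16 and 15 are traced to 13 by cutting the C10–O bond, through the C1=C10 enolate 14. This must come before the lactone, because a butenolide γ-hydrogen is more acidic than the ketone α-hydrogens. It also removes the racemic C10 centre that comes from the arene precursor. At 13 the C1 ketone is the only enolizable carbonyl.

C6 carbinol. 13 and 12 lead back to enone 11. Reduction of the C6 carbonyl is the first enantioselective step, and an enone is the substrate class for which catalyst-controlled carbonyl reduction is best established.

Alkene position. The C4=C5 alkene of 11 is traced to the C3=C4 alkene of 9 through the C4 carbinol 10. In 9 the alkene is β,γ to both ketones, so a base would conjugate it in either direction. Radical hydration distinguishes the two sides through the methyl branch, because only C4 gives a tertiary radical, and the subsequent syn elimination needs no base.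

C1=C6 bond (key disconnection). The C1 and C6 carbonyl groups of 9 are rejoined to the tetrasubstituted alkene of bicycle 7. Nothing else gives both ring oxygens and the ten-membered ring at once; the forward reaction has only to cleave one alkene in the presence of another.

Dearomatization. 7 comes from ketal 6 by Birch reduction and 6 from tetralone 4. A fully aromatic methoxynaphthalene was considered, but its oxygenated ring can protonate at a fusion carbon instead of the methyl-bearing carbon. The oxygenated ring is therefore brought in at the ketone level, and only the trialkylbenzene ring, whose regiochemistry is unambiguous, is reduced.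

Annulation. 4 is cut at the two bonds to the three-carbon unit: acid chloride 2 (from acid 1) acylates propene 3, and the resulting cation closes onto the arene.

## Alternatives that were turned down

Alternative 1: The lactone O–C12 bond and the epoxide C4–O bond are cut together. The ten-membered ring would then carry a free tertiary hydroxyl at C4, a cis-5,6-epoxide and a C12 methyl ester on the 7(11)-alkene. In the forward step a catalytic amidine base triggers a Payne rearrangement: the C4 alkoxide opens the epoxide at C5 with inversion, and the released C6 alkoxide lactonizes, giving A1, the target with a silyl ether at C13.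
- For: the trans-epoxide is guaranteed by the SN2 inversion, two rings form in one mild step, and lactonization pulls the Payne equilibrium. On epoxide geometry it is stronger than the chosen route, which depends on an E-alkene.
- Against: the cascade presupposes the ten-membered ring with its tetrasubstituted alkene and four stereocentres, which it does not help to build. The C4 alkoxide is 1,4 to the C1 ketone and can add to it across the ring. The C8 and C10 esters are exposed to alkoxides. A1 still needs a silyl-for-acetyl exchange.
- Comparison: the chosen strategy gives the medium ring without any cyclization, from a precursor made in four steps.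

Alternative 2: The ring is cut at C3–C4 and traced to a cis-1-vinyl-2-alkenylcyclohexanol. The alkoxide-accelerated [3,3] shift forms C3–C4, breaks C1–C6 and gives the ring-enlarged enone A2.
- For: it is also a ring expansion, and it sets the C4 carbinol centre in the ring-forming event through an ordered transition state, with C8 and C10 carried in from a six-membered ring. On stereocontrol in the key step it is stronger, since the ozonolysis creates no stereocentre.
- Against: A2 has a (Z)-C5=C6 alkene, so both C5 and C6 must still be oxygenated with the right sense and the epoxide closed separately. It carries three 4-methoxybenzyl and two silyl ethers, and the butenolide has to be made by oxidizing a bis(alkoxymethyl)alkylidene. The vinyl terminus that becomes C4 is fully substituted, which slows the shift.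
- Comparison: building the divinylcyclohexanol with three stereocentres costs far more than four steps. The chosen route delivers the C1 and C6 oxygens in the key step itself.

Alternative 3: The ring is cut at C7–C8. An open-chain aldehyde carrying a C7-bromo butenolide would close under cathodically regenerated divalent chromium (CrCl2 with NiCl2) to A3, the 8-hydroxy compound lacking the tiglate. A3 is the same compound as 26 of the chosen route.
- For: it is convergent, the butenolide, epoxide and C10 centre are made in acyclic fragments, and it ends one acylation from the target. On convergence and late-stage simplicity it is stronger than the linear chosen route.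
- Against: a ten-membered ring must be closed by C–C bond formation at a tetrasubstituted, electron-poor alkenyl carbon, against medium-ring strain and under dilution. The C8 configuration is set in that closure with no evident control. The aldehyde is β to the tertiary acetate (elimination), and the α-acyloxy ketone is reducible by divalent chromium.
- Comparison: the chosen route never cyclizes the medium ring and sets C8 by a catalyst-controlled ketone reduction.

Key step: step 5

Remarks on the chemistry:
- Ten-membered compounds are numbered as in germacranes (C1–C10 in the ring, C11–C13 on the lactone side, C14 on C10, C15 on C4); the cyclodecane names use the same locants.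
- Compounds 4, 6, 7, 9 and 11 are racemic and one enantiomer is drawn; 8 and 10 are diastereomer mixtures; 12 and 13 have one C6 configuration but both C10 configurations.
- It is assumed that the (+)-enantiomer of the oxaziridine is the one that attacks the Re face of C10 in step 10; if not, the (−)-enantiomer is used.

## Route

Step 1
Reactants: 1 3-methylphenylacetic acid
Product: 2 3-methylphenylacetyl chloride
Conditions: SOCl2, DMF (cat.), toluene, 60 °C
Reagents that add atoms: thionyl chloride, O=S(Cl)Cl
Why: Acid chloride formation through the chlorosulfite; the benzylic methylene is untouched and the crude chloride is used after evaporation.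

Step 2
Reactants: 2 3-methylphenylacetyl chloride; 3 propene
Product: 4 rac-4,7-dimethyl-3,4-dihydronaphthalen-2(1H)-one
Conditions: AlCl3 (2 equiv), CH2Cl2, −10 °C → rt; ice/HCl
Reagents that add atoms: none
Why: Friedel–Crafts acylation of the alkene at its terminal carbon (Darzens–Nenitzescu type) gives a cation at the methyl-bearing carbon, which alkylates the ring ortho to the side chain and para to the aryl methyl group, the less hindered and more activated site; the ethylene version of this 2-tetralone annulation is standard. The new stereocentre forms as a racemate and is erased in step 10.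

Step 3
Reactants: 4 rac-4,7-dimethyl-3,4-dihydronaphthalen-2(1H)-one; 5 ethylene glycol
Product: 6 rac-4',7'-dimethyl-3',4'-dihydro-1'H-spiro[1,3-dioxolane-2,2'-naphthalene]
Conditions: TsOH·H2O (cat.), toluene, reflux, Dean–Stark
Reagents that add atoms: none
Why: Acid-catalysed ketalization with azeotropic removal of water; the dioxolane masks the future C8 oxygen and is stable to dissolving metal and to ozone.

Step 4
Reactants: 6 rac-4',7'-dimethyl-3',4'-dihydro-1'H-spiro[1,3-dioxolane-2,2'-naphthalene]
Product: 7 rac-4',7'-dimethyl-3',4',5',8'-tetrahydro-1'H-spiro[1,3-dioxolane-2,2'-naphthalene]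
Conditions: Li, NH3 (l), THF, t-BuOH, −78 → −33 °C; NH4Cl
Reagents that add atoms: none
Why: Birch reduction of a 1,2,4-trialkylbenzene: protonation occurs at the two unsubstituted, para-related carbons C5' and C8', so all alkyl-bearing carbons stay sp2 and the ring-fusion bond becomes the only tetrasubstituted alkene. The ketal carbon is not benzylic and is inert.

Step 5
Reactants: 7 rac-4',7'-dimethyl-3',4',5',8'-tetrahydro-1'H-spiro[1,3-dioxolane-2,2'-naphthalene]
Product: 9 rac-(3Z)-4,10-dimethylcyclodec-3-ene-1,6,8-trione 8-(ethylene ketal), via secondary ozonide 8 (not isolated)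
Conditions: O3 (1.0 equiv, titrated solution in CH2Cl2), CH2Cl2, −78 °C; then PPh3, −78 °C → rt
Reagents that add atoms: ozone, [O-][O+]=O
Why: Ozone adds as an electrophilic 1,3-dipole to the ring-fusion alkene (germacrane C1=C6); the primary ozonide fragments in the Criegee manner into a ketone and a carbonyl oxide that stay tied by both carbon bridges and recombine to the bicyclic ozonide 8, which PPh3 reduces to the two ketones. The closest known reactions are the ozonolysis of 1,2,3,4,5,6,7,8-octahydronaphthalene to cyclodecane-1,6-dione and of 1,4,5,8-tetrahydronaphthalene to the corresponding cyclodecadienedione. The ten-membered ring is not closed by bond formation: it is the perimeter of the bicycle and is released when the bond shared by the two six-membered rings is cut, so no cyclization entropy or transannular strain is paid. No stereocentre is created; C10 stays racemic and the C3=C4 alkene keeps the Z geometry it had in the six-membered ring. The step needs chemoselectivity between the tetrasubstituted fusion alkene and the trisubstituted alkene: the former carries four alkyl groups and is the more electron-rich, and exactly one equivalent of ozone is metered in at −78 °C. The dioxolane is inert to ozone, and the neutral phosphine work-up avoids the transannular aldol of the 1,6-diketone.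

Step 6
Reactants: 9 rac-(3Z)-4,10-dimethylcyclodec-3-ene-1,6,8-trione 8-(ethylene ketal)
Product: 10 rac-4-hydroxy-4,10-dimethylcyclodecane-1,6,8-trione 8-(ethylene ketal) as a mixture of diastereomers
Conditions: Co(acac)2 (20 mol%), PhSiH3, O2 (1 atm), THF, 0 °C → rt
Reagents that add atoms: dioxygen, O=O
Why: Mukaiyama hydration: hydrogen-atom transfer from a cobalt hydride to C3 gives the tertiary C4 radical, which is trapped by O2 and reduced to the alcohol. The regiochemistry follows radical stability and not enolization, so the alkene is functionalized towards C6 only, although both ketones are β,γ to it; the C4 configuration is irrelevant.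

Step 7
Reactants: 10 rac-4-hydroxy-4,10-dimethylcyclodecane-1,6,8-trione 8-(ethylene ketal)
Product: 11 rac-(4E)-4,10-dimethylcyclodec-4-ene-1,6,8-trione 8-(ethylene ketal)
Conditions: Burgess reagent, benzene, 50 °C
Reagents that add atoms: none
Why: Burgess dehydration: the tertiary alcohol is converted into its sulfamate, which collapses by syn elimination towards the C5 hydrogens acidified by the C6 carbonyl, so the alkene should form in conjugation with C6 only and without base. Syn eliminations in ten-membered rings (Cope and Hofmann eliminations of cyclodecyl derivatives) favour the E-cycloalkene, and the E-enone is expected on that ground.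

Step 8
Reactants: 11 rac-(4E)-4,10-dimethylcyclodec-4-ene-1,6,8-trione 8-(ethylene ketal)
Product: 12 (4E,6S)-6-hydroxy-4,10-dimethylcyclodec-4-ene-1,8-dione 8-(ethylene ketal) as both C10 epimers
Conditions: (R)-2-methyl-CBS-oxazaborolidine (0.3 equiv), catecholborane (1.2 equiv), toluene, −78 °C
Reagents that add atoms: none
Why: Corey–Bakshi–Shibata reduction: the enone carbonyl, more Lewis-basic and less hindered than the α-branched C1 ketone, binds the catalyst boron anti to the alkenyl flank (large group) and takes hydride on the face that gives the (6S)-carbinol with the (R)-catalyst. C10 is untouched, so two C10 epimers with the same C6 configuration are carried on together.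

Step 9
Reactants: 12 (4E,6S)-6-hydroxy-4,10-dimethylcyclodec-4-ene-1,8-dione 8-(ethylene ketal)
Product: 13 (4E,6S)-4,10-dimethyl-6-(triethylsilyloxy)cyclodec-4-ene-1,8-dione 8-(ethylene ketal) as both C10 epimers
Conditions: TESCl, imidazole, DMF, 0 °C
Reagents that add atoms: chlorotriethylsilane, CC[Si](Cl)(CC)CC
Why: Silylation of the secondary allylic alcohol; the silyl ether blocks the transannular hemiketal with C1 and keeps a C6 alkoxide out of the enolate chemistry of step 10.

Step 10
Reactants: 13 (4E,6S)-4,10-dimethyl-6-(triethylsilyloxy)cyclodec-4-ene-1,8-dione 8-(ethylene ketal)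
Product: 15 (4E,6S,10R)-10-hydroxy-4,10-dimethyl-6-(triethylsilyloxy)cyclodec-4-ene-1,8-dione 8-(ethylene ketal), via potassium enolate 14 (not isolated)
Conditions: KN(SiMe3)2 (0.95 equiv), THF, −78 → 0 °C; then (+)-(camphorsulfonyl)oxaziridine, −78 °C; NH4Cl
Reagents that add atoms: (+)-(2R,8aS)-(camphorsulfonyl)oxaziridine, CC1(C)C2CCC13CS(=O)(=O)N4OC34C2
Why: Davis oxidation: with a slight deficit of base at 0 °C the C1 ketone, the only enolizable carbonyl, equilibrates mainly to the more substituted C1=C10 enolate 14, in which the C10 centre of both epimers is erased. The chiral oxaziridine then delivers oxygen to the Re face of C10 under reagent control to give (10R); since C6 is fixed, any (10S) product is a diastereomer and is removed by chromatography.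

Step 11
Reactants: 15 (4E,6S,10R)-10-hydroxy-4,10-dimethyl-6-(triethylsilyloxy)cyclodec-4-ene-1,8-dione 8-(ethylene ketal)
Product: 16 (4E,6S,10R)-10-acetoxy-4,10-dimethyl-6-(triethylsilyloxy)cyclodec-4-ene-1,8-dione 8-(ethylene ketal)
Conditions: Ac2O, Et3N, DMAP, CH2Cl2, 40 °C
Reagents that add atoms: acetic anhydride, CC(=O)OC(C)=O
Why: DMAP-catalysed acetylation of the tertiary α-hydroxy ketone, warmed because the alcohol is tertiary; nothing else in 15 can be acylated.

Step 12
Reactants: 16 (4E,6S,10R)-10-acetoxy-4,10-dimethyl-6-(triethylsilyloxy)cyclodec-4-ene-1,8-dione 8-(ethylene ketal)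
Product: 17 (4E,6S,10R)-10-acetoxy-6-hydroxy-4,10-dimethylcyclodec-4-ene-1,8-dione
Conditions: PPTS, acetone/H2O, 50 °C
Reagents that add atoms: water, O
Why: Mild acid-catalysed hydrolysis removes the dioxolane and the triethylsilyl ether in one operation. It is placed before the epoxide is made, so the only acid-sensitive group present is the allylic alcohol, which pyridinium tosylate should not ionize.

Step 13
Reactants: 17 (4E,6S,10R)-10-acetoxy-6-hydroxy-4,10-dimethylcyclodec-4-ene-1,8-dione
Product: 18 (4R,5R,6S,10R)-10-acetoxy-4,5-epoxy-6-hydroxy-4,10-dimethylcyclodecane-1,8-dione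
Conditions: mCPBA, NaHCO3, CH2Cl2, 0 °C
Reagents that add atoms: 3-chloroperoxybenzoic acid, OOC(=O)c1cccc(Cl)c1
Why: Hydroxyl-directed Prilezhaev (Henbest) epoxidation: A(1,3) strain between the C4 methyl group and the C6 substituents holds H6 in the alkene plane, and the hydrogen-bonded peracid attacks the face that carries the hydroxyl, which is also the outer face of the ring, giving the threo epoxy alcohol. Syn addition to the E-alkene makes the epoxide trans, so (6S) becomes (4R,5R); Baeyer–Villiger oxidation of the ketones is far slower at 0 °C.

Step 14
Reactants: 18 (4R,5R,6S,10R)-10-acetoxy-4,5-epoxy-6-hydroxy-4,10-dimethylcyclodecane-1,8-dione; 19 methyl chlorooxoacetate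
Product: 20 (4R,5R,6S,10R)-10-acetoxy-4,5-epoxy-6-(methoxyoxalyloxy)-4,10-dimethylcyclodecane-1,8-dione
Conditions: pyridine, CH2Cl2, −40 °C
Reagents that add atoms: none
Why: Acylation of the only free hydroxyl by the acid chloride end of 19; the methyl ester end is kept as the electrophile for the ring closure.

Step 15
Reactants: 20 (4R,5R,6S,10R)-10-acetoxy-4,5-epoxy-6-(methoxyoxalyloxy)-4,10-dimethylcyclodecane-1,8-dione
Product: 21 (4R,5R,6S,10R)-10-acetoxy-4,5-epoxy-11-hydroxy-1,8-dioxo-13-norgermacr-7(11)-en-12,6-olide
Conditions: LiN(SiMe3)2 (2.1 equiv), THF, −78 → −40 °C; then 1 M HCl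
Reagents that add atoms: none
Why: Dieckmann-type (intramolecular Claisen) condensation: the C8 ketone is deprotonated at C7, the less hindered of its α-positions (C9 is neopentyl), and the enolate attacks the distal, highly electrophilic oxalate carbonyl in a 5-exo-trig closure. Loss of methoxide gives the α-keto lactone, which the second equivalent of base traps as its enolate, making the closure irreversible; the low temperature is meant to keep β-elimination of the C6 and C10 acyloxy groups behind the ring closure.

Step 16
Reactants: 21 (4R,5R,6S,10R)-10-acetoxy-4,5-epoxy-11-hydroxy-1,8-dioxo-13-norgermacr-7(11)-en-12,6-olide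
Product: 22 (4R,5R,6S,10R)-10-acetoxy-4,5-epoxy-1,8-dioxo-11-(trifluoromethanesulfonyloxy)-13-norgermacr-7(11)-en-12,6-olide
Conditions: PhNTf2, Et3N, CH2Cl2, 0 °C
Reagents that add atoms: N-phenylbis(trifluoromethanesulfonimide), O=S(=O)(N(c1ccccc1)S(=O)(=O)C(F)(F)F)C(F)(F)F
Why: O-Sulfonylation of the acidic enol, a vinylogous carboxylic acid, with a mild triflating agent gives the α-triflyloxy butenolide needed for coupling at C11.

Step 17
Reactants: 22 (4R,5R,6S,10R)-10-acetoxy-4,5-epoxy-1,8-dioxo-11-(trifluoromethanesulfonyloxy)-13-norgermacr-7(11)-en-12,6-olide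
Product: 23 (4R,5R,6S,8S,10R)-10-acetoxy-4,5-epoxy-8-hydroxy-1-oxo-11-(trifluoromethanesulfonyloxy)-13-norgermacr-7(11)-en-12,6-olide
Conditions: (R)-2-methyl-CBS-oxazaborolidine (1.0 equiv), catecholborane, CH2Cl2/toluene, −78 °C
Reagents that add atoms: none
Why: Corey–Bakshi–Shibata reduction of the C8 ketone, flanked by the fully substituted alkene carbon C7 (large) and the C9 methylene (small): the (R)-catalyst should give the (8S)-alcohol. The C1 ketone sits next to the quaternary C10 and is too hindered to compete, and the new alcohol cannot translactonize because the bicyclic intermediate would put the C7=C11 alkene at a bridgehead.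

Step 18
Reactants: 23 (4R,5R,6S,8S,10R)-10-acetoxy-4,5-epoxy-8-hydroxy-1-oxo-11-(trifluoromethanesulfonyloxy)-13-norgermacr-7(11)-en-12,6-olide; 24 (tributylstannyl)methanol
Product: 25 (4R,5R,6S,8S,10R)-10-acetoxy-4,5-epoxy-8,13-dihydroxy-1-oxogermacr-7(11)-en-12,6-olide
Conditions: Pd(PPh3)4 (cat.), LiCl, 1,4-dioxane, 90 °C
Reagents that add atoms: none
Why: Stille coupling: oxidative addition into the electron-poor C11–OTf bond, chloride-assisted transfer of the hydroxymethyl group from tin and reductive elimination install C13. It is run on the C8 alcohol so that no γ-hydroxy enone able to close to a furan arises, and before the allylic esters exist, which zerovalent palladium could ionize.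

Step 19
Reactants: 25 (4R,5R,6S,8S,10R)-10-acetoxy-4,5-epoxy-8,13-dihydroxy-1-oxogermacr-7(11)-en-12,6-olide
Product: 26 (4R,5R,6S,8S,10R)-10,13-diacetoxy-4,5-epoxy-8-hydroxy-1-oxogermacr-7(11)-en-12,6-olide
Conditions: AcCl (1.05 equiv), 2,4,6-collidine, CH2Cl2, −78 °C
Reagents that add atoms: acetyl chloride, CC(Cl)=O
Why: Selective acetylation of the primary allylic alcohol with acetyl chloride and a hindered base at low temperature; the secondary C8 alcohol reacts much more slowly.

Step 20
Reactants: 26 (4R,5R,6S,8S,10R)-10,13-diacetoxy-4,5-epoxy-8-hydroxy-1-oxogermacr-7(11)-en-12,6-olide; 27 (E)-2-methylbut-2-enoyl chloride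
Product: 28 (4R,5R,6S,8S,10R)-10,13-diacetoxy-4,5-epoxy-1-oxo-8-[(E)-2-methylbut-2-enoyloxy]germacr-7(11)-en-12,6-olide (CNP0175424.1)
Conditions: pyridine, DMAP (cat.), CH2Cl2, 0 °C → rt
Reagents that add atoms: none
Why: DMAP-catalysed acylation of the remaining secondary alcohol; the E geometry of the tigloyl group is the stable one and is kept, and the mild base leaves the butenolide and the epoxide alone.

## Compound list

1 | 3-methylphenylacetic acid | Cc1cccc(CC(=O)O)c1 | starting material
2 | 3-methylphenylacetyl chloride | Cc1cccc(CC(=O)Cl)c1 | intermediate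
3 | propene | CC=C | starting material
4 | rac-4,7-dimethyl-3,4-dihydronaphthalen-2(1H)-one (one enantiomer drawn) | C[C@@H]1CC(=O)Cc2cc(C)ccc21 | intermediate
5 | ethylene glycol | OCCO | starting material
6 | rac-4',7'-dimethyl-3',4'-dihydro-1'H-spiro[1,3-dioxolane-2,2'-naphthalene] (one enantiomer drawn) | C[C@@H]1CC2(OCCO2)Cc3cc(C)ccc31 | intermediate
7 | rac-4',7'-dimethyl-3',4',5',8'-tetrahydro-1'H-spiro[1,3-dioxolane-2,2'-naphthalene] (one enantiomer drawn) | C[C@@H]1CC2(OCCO2)CC3=C1CC=C(C)C3 | intermediate
8 | secondary ozonide of 7 (1,2,4-trioxolane across C1 and C6, diastereomer mixture) | C[C@@H]1CC2(OCCO2)CC34C/C(C)=C\CC1(OO3)O4 | intermediate (not isolated)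
9 | rac-(3Z)-4,10-dimethylcyclodec-3-ene-1,6,8-trione 8-(ethylene ketal) (one enantiomer drawn) | C[C@@H]1CC2(OCCO2)CC(=O)C/C(C)=C\CC1=O | intermediate
10 | rac-4-hydroxy-4,10-dimethylcyclodecane-1,6,8-trione 8-(ethylene ketal) (diastereomer mixture) | CC1CC2(OCCO2)CC(=O)CC(C)(O)CCC1=O | intermediate
11 | rac-(4E)-4,10-dimethylcyclodec-4-ene-1,6,8-trione 8-(ethylene ketal) (one enantiomer drawn) | C[C@@H]1CC2(OCCO2)CC(=O)/C=C(\C)CCC1=O | intermediate
12 | (4E,6S)-6-hydroxy-4,10-dimethylcyclodec-4-ene-1,8-dione 8-(ethylene ketal) (both C10 epimers) | CC1CC2(OCCO2)C[C@H](O)/C=C(\C)CCC1=O | intermediate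
13 | (4E,6S)-4,10-dimethyl-6-(triethylsilyloxy)cyclodec-4-ene-1,8-dione 8-(ethylene ketal) (both C10 epimers) | CC1CC2(OCCO2)C[C@H](O[Si](CC)(CC)CC)/C=C(\C)CCC1=O | intermediate
14 | potassium C1=C10 enolate of 13 | CC=1CC2(OCCO2)C[C@H](O[Si](CC)(CC)CC)/C=C(\C)CCC=1[O-].[K+] | intermediate (not isolated)
15 | (4E,6S,10R)-10-hydroxy-4,10-dimethyl-6-(triethylsilyloxy)cyclodec-4-ene-1,8-dione 8-(ethylene ketal) | C[C@@]1(O)CC2(OCCO2)C[C@H](O[Si](CC)(CC)CC)/C=C(\C)CCC1=O | intermediate
16 | (4E,6S,10R)-10-acetoxy-4,10-dimethyl-6-(triethylsilyloxy)cyclodec-4-ene-1,8-dione 8-(ethylene ketal) | C[C@@]1(OC(C)=O)CC2(OCCO2)C[C@H](O[Si](CC)(CC)CC)/C=C(\C)CCC1=O | intermediate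
17 | (4E,6S,10R)-10-acetoxy-6-hydroxy-4,10-dimethylcyclodec-4-ene-1,8-dione | C[C@@]1(OC(C)=O)CC(=O)C[C@H](O)/C=C(\C)CCC1=O | intermediate
18 | (4R,5R,6S,10R)-10-acetoxy-4,5-epoxy-6-hydroxy-4,10-dimethylcyclodecane-1,8-dione | C[C@@]1(OC(C)=O)CC(=O)C[C@H](O)[C@H]2O[C@]2(C)CCC1=O | intermediate
19 | methyl chlorooxoacetate | COC(=O)C(Cl)=O | starting material
20 | (4R,5R,6S,10R)-10-acetoxy-4,5-epoxy-6-(methoxyoxalyloxy)-4,10-dimethylcyclodecane-1,8-dione | C[C@@]1(OC(C)=O)CC(=O)C[C@H](OC(=O)C(=O)OC)[C@H]2O[C@]2(C)CCC1=O | intermediate
21 | (4R,5R,6S,10R)-10-acetoxy-4,5-epoxy-11-hydroxy-1,8-dioxo-13-norgermacr-7(11)-en-12,6-olide | O=C1C[C@@](C)(OC(C)=O)C(=O)CC[C@@]2(C)O[C@@H]2[C@H]2OC(=O)C(O)=C12 | intermediate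
22 | (4R,5R,6S,10R)-10-acetoxy-4,5-epoxy-1,8-dioxo-11-(trifluoromethanesulfonyloxy)-13-norgermacr-7(11)-en-12,6-olide | O=C1C[C@@](C)(OC(C)=O)C(=O)CC[C@@]2(C)O[C@@H]2[C@H]2OC(=O)C(OS(=O)(=O)C(F)(F)F)=C12 | intermediate
23 | (4R,5R,6S,8S,10R)-10-acetoxy-4,5-epoxy-8-hydroxy-1-oxo-11-(trifluoromethanesulfonyloxy)-13-norgermacr-7(11)-en-12,6-olide | O[C@H]1C[C@@](C)(OC(C)=O)C(=O)CC[C@@]2(C)O[C@@H]2[C@H]2OC(=O)C(OS(=O)(=O)C(F)(F)F)=C12 | intermediate
24 | (tributylstannyl)methanol | CCCC[Sn](CO)(CCCC)CCCC | starting material
25 | (4R,5R,6S,8S,10R)-10-acetoxy-4,5-epoxy-8,13-dihydroxy-1-oxogermacr-7(11)-en-12,6-olide | O[C@H]1C[C@@](C)(OC(C)=O)C(=O)CC[C@@]2(C)O[C@@H]2[C@H]2OC(=O)C(CO)=C12 | intermediate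
26 | (4R,5R,6S,8S,10R)-10,13-diacetoxy-4,5-epoxy-8-hydroxy-1-oxogermacr-7(11)-en-12,6-olide | O[C@H]1C[C@@](C)(OC(C)=O)C(=O)CC[C@@]2(C)O[C@@H]2[C@H]2OC(=O)C(COC(C)=O)=C12 | intermediate
27 | (E)-2-methylbut-2-enoyl chloride (tigloyl chloride) | C/C=C(\C)C(Cl)=O | starting material
28 | (4R,5R,6S,8S,10R)-10,13-diacetoxy-4,5-epoxy-1-oxo-8-[(E)-2-methylbut-2-enoyloxy]germacr-7(11)-en-12,6-olide (CNP0175424.1) | C/C=C(\C)C(=O)O[C@H]1C[C@@](C)(OC(C)=O)C(=O)CC[C@@]2(C)O[C@@H]2[C@H]2OC(=O)C(COC(C)=O)=C12 | target

## Step count and least certain steps

Total step count: 20. Longest linear sequence: 20 steps from 1 (3, 5, 19, 24 and 27 are bought).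

Step 5 (key step). Most likely failure: over-oxidation, in which ozone also cleaves the trisubstituted alkene once the fusion alkene is used up, and transannular aldol closure of the 1,6-diketone during work-up. Fallback: it sets out from 7. Peracid epoxidation with mCPBA, which picks the most nucleophilic, tetrasubstituted alkene, gives the ring-fusion epoxide F1. Cleavage of F1 with H5IO6 in aqueous THF at 0 °C gives the same diketone, and the route is rejoined at 9.

Step 2. Most likely failure: competing isopropylation of the arene by propene, oligomerization of the alkene, and ring closure at the position ortho to the methyl group. Fallback: it sets out from 2. AlCl3-mediated acylative annulation with propyne gives 4,7-dimethylnaphthalen-2-ol F2. O-Methylation (Me2SO4, K2CO3) gives 3-methoxy-1,6-dimethylnaphthalene F3. Li/NH3/EtOH reduction of both rings gives rac-2-methoxy-4,7-dimethyl-1,4,5,8-tetrahydronaphthalene F4, and exchange of the enol ether with 5 (TsOH cat.) leads back to 7. This is held in reserve because protonation of the methoxy ring at a fusion carbon is a real competitor in the second reduction.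

Step 7. Most likely failure: loss of geometric control in the syn elimination, giving the Z-enone, or elimination away from C5. Fallback: it sets out from 10. If the elimination gives the (4Z)-enone F5, it is reduced as in step 8 to the (4Z,6S)-allylic alcohol F6 and epoxidized with mCPBA to the cis-epoxy alcohol F7. The alkene is then re-formed with inverted geometry by LiPPh2 (anti opening at C5), then MeI (syn collapse of the betaine), and the route is rejoined at 12.

Step 8. Most likely failure: insufficient chemoselectivity, with the C1 ketone reduced alongside the enone, and a weaker facial preference because the C7 methylene is β-branched. Fallback: it sets out from 11. The saturated C1 ketone is masked selectively as its dimethyl ketal F8 (HC(OMe)3, MeOH, PPTS; the enone does not ketalize). The same reduction then gives the allylic alcohol F9, and brief PPTS in wet acetone at room temperature removes the dimethyl ketal but not the dioxolane, returning to 12.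

Step 10. Most likely failure: poor regioselectivity of enolization (C2 instead of C10) and a modest facial preference of the oxaziridine for a tetrasubstituted dialkyl enolate. Fallback: it sets out from 13. Equilibrating silylation (TMSCl, NaI, Et3N, MeCN) gives the more substituted trimethylsilyl enol ether F10. Rubottom oxidation with dimethyldioxirane at −78 °C, which attacks the enol ether much faster than the C4=C5 alkene, gives both C10 alcohols, and the (10R)-diastereomer is separated by chromatography, rejoining at 15.

Step 15. Most likely failure: β-elimination of the oxalate at C6 or of the acetate at C10 from the ketone enolates outrunning the ring closure, and consumption of base at C2. Fallback: it sets out from 18 and leaves out step 14. With LiN(SiMe3)2 (2.2 equiv) the free hydroxy ketone gives the C6 alkoxide and the C7 enolate, so no acyloxy leaving group is present. Dimethyl oxalate then acylates C7 to the keto ester F11, whose C6 alkoxide closes the lactone with loss of methanol, and the route is rejoined at 21.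

## Further compounds

F1 | step 5 | rac-4a',8a'-epoxy-4',7'-dimethyl-3',4',4a',5',8',8a'-hexahydro-1'H-spiro[1,3-dioxolane-2,2'-naphthalene] | C[C@@H]1CC2(OCCO2)CC34OC13CC=C(C)C4
F2 | step 2 | 4,7-dimethylnaphthalen-2-ol | Oc1cc(C)c2ccc(C)cc2c1
F3 | step 2 | 3-methoxy-1,6-dimethylnaphthalene | COc1cc(C)c2ccc(C)cc2c1
F4 | step 2 | rac-2-methoxy-4,7-dimethyl-1,4,5,8-tetrahydronaphthalene | COC1=CC(C)C2=C(C1)CC(C)=CC2
F5 | step 7 | rac-(4Z)-4,10-dimethylcyclodec-4-ene-1,6,8-trione 8-(ethylene ketal) | C[C@@H]1CC2(OCCO2)CC(=O)/C=C(/C)CCC1=O
F6 | step 7 | (4Z,6S)-6-hydroxy-4,10-dimethylcyclodec-4-ene-1,8-dione 8-(ethylene ketal) (both C10 epimers) | CC1CC2(OCCO2)C[C@H](O)/C=C(/C)CCC1=O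
F7 | step 7 | (4S,5R,6S)-4,5-epoxy-6-hydroxy-4,10-dimethylcyclodecane-1,8-dione 8-(ethylene ketal) (both C10 epimers) | CC1CC2(OCCO2)C[C@H](O)[C@H]2O[C@@]2(C)CCC1=O
F8 | step 8 | rac-(4E)-1,1-dimethoxy-4,10-dimethylcyclodec-4-ene-6,8-dione 8-(ethylene ketal) | C[C@@H]1CC2(OCCO2)CC(=O)/C=C(\C)CCC1(OC)OC
F9 | step 8 | (4E,6S)-6-hydroxy-1,1-dimethoxy-4,10-dimethylcyclodec-4-en-8-one ethylene ketal (both C10 epimers) | CC1CC2(OCCO2)C[C@H](O)/C=C(\C)CCC1(OC)OC
F10 | step 10 | C1=C10 trimethylsilyl enol ether of 13 | CC=1CC2(OCCO2)C[C@H](O[Si](CC)(CC)CC)/C=C(\C)CCC=1O[Si](C)(C)C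
F11 | step 15 | (4R,5R,6S,10R)-10-acetoxy-4,5-epoxy-6-hydroxy-7-(methoxyoxalyl)-4,10-dimethylcyclodecane-1,8-dione (C7 epimers, not isolated) | C[C@@]1(OC(C)=O)CC(=O)C(C(=O)C(=O)OC)[C@H](O)[C@H]2O[C@]2(C)CCC1=O
A1 | alternative 1 | 13-O-(tert-butyldimethylsilyl)-13-deacetyl analogue of the target | C/C=C(\C)C(=O)O[C@H]1C[C@@](C)(OC(C)=O)C(=O)CC[C@@]2(C)O[C@@H]2[C@H]2OC(=O)C(CO[Si](C)(C)C(C)(C)C)=C12
A2 | alternative 2 | ten-membered (Z)-5-en-1-one with C4 triethylsilyloxy, C8 tert-butyldimethylsilyloxy, C10 4-methoxybenzyloxy and a bis(4-methoxybenzyloxymethyl)methylidene group on C7 | O=C1CC[C@@](C)(O[Si](CC)(CC)CC)/C=C\C(=C(COCc2ccc(OC)cc2)COCc2ccc(OC)cc2)[C@@H](O[Si](C)(C)C(C)(C)C)C[C@@]1(C)OCc1ccc(OC)cc1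
A3 | alternative 3 | 8-hydroxy macrocycle lacking the tiglate (identical with 26) | O[C@H]1C[C@@](C)(OC(C)=O)C(=O)CC[C@@]2(C)O[C@@H]2[C@H]2OC(=O)C(COC(C)=O)=C12
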